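**Plan**
- Retrosynthesis: cut the C1–O ester bond. Then, in the lactone (O1, C2 = carbonyl, C3 = alkylidene carbon, C4 = CHOH, C5 = CH–O), cut O1–C5 and C2–C3 together, so that CO2 is removed between a C3 alkenyl anion and a C5 electrophile. Then cut the C5 side-chain alkene (Wittig), the C(sp)–C(sp2) bond (Sonogashira) and the C8–C9 bond of the chain.
- Enabling feature: C3 is an sp2 carbon that can be lithiated with fixed geometry. C5 is allylic to the 2-methylprop-1-enyl group and vicinal to the C4 oxygen, so a temporary 1,3-dioxolane ring over O–C4/O–C5 (a cyclic orthoformate) can be ionised to a dioxolan-2-ylium ion, which the newly made carboxylate opens at C5.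
- Forward: nerol is extended to a C11 enyne, joined to a C3 iodoallyl alcohol, epoxidised, and the 2-methylprop-1-enyl group is added by Wittig reaction. The epoxide is turned into the threo diol, then the alkenyl iodide and the orthoformate. The lactone (the only ring) closes in the key step, and the ester is made last.
- Stereochemistry: C4 and C5 come from one Sharpless epoxidation (L-(+)-diethyl tartrate). The epoxide oxygen stays on C4 throughout; C5 is retained in the CO2 insertion and inverted in the key step. The 3E alkene comes from syn hydrostannation, 2Z from nerol and 6E from the selenium dioxide oxidation.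

Key step: step 12

Assumption: (2E)-3-iodoprop-2-en-1-ol (8) and (2E)-3-methylpent-2-enoic acid (26) are taken as purchasable building blocks.

**Step 1**
Reactants: 1 nerol, (2Z)-3,7-dimethylocta-2,6-dien-1-ol
Product: 2 tert-butyl{[(2Z)-3,7-dimethylocta-2,6-dien-1-yl]oxy}dimethylsilane
Conditions: TBSCl, imidazole, CH2Cl2, 0 °C → rt
Reagents that add atoms: tert-butyldimethylsilyl chloride, CC(C)(C)[Si](C)(C)Cl
Why: Standard silylation of a primary alcohol, which masks the C1 oxygen through the organometallic steps and carries the 2Z alkene of nerol unchanged into the target.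

**Step 2**
Reactants: 2 nerol silyl ether
Product: 3 (2E,6Z)-8-{[tert-butyl(dimethyl)silyl]oxy}-2,6-dimethylocta-2,6-dien-1-ol
Conditions: SeO2 (cat.), tBuOOH, salicylic acid (cat.), CH2Cl2, 0 °C → rt
Reagents that add atoms: tert-butyl hydroperoxide, CC(C)(C)OO
Why: Selenium dioxide allylic oxidation (ene reaction, then [2,3]-sigmatropic shift) should attack the more electron-rich terminal alkene at its (E)-methyl group and so give the (E)-allylic alcohol, which fixes the 6E geometry of the chain.

**Step 3**
Reactants: 3 allylic alcohol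
Product: 4 {[(2Z,6E)-8-bromo-3,7-dimethylocta-2,6-dien-1-yl]oxy}(tert-butyl)dimethylsilane
Conditions: CBr4, PPh3, CH2Cl2, −20 → 0 °C
Reagents that add atoms: tetrabromomethane, BrC(Br)(Br)Br
Why: Appel bromination of a primary allylic alcohol proceeds by SN2 displacement of the oxyphosphonium group, so neither alkene geometry nor the silyl ether should be touched.

**Step 4**
Reactants: 4 allylic bromide, 5 3-bromoprop-1-yne (propargyl bromide)
Product: 7 tert-butyl{[(2Z,6E)-3,7-dimethylundeca-2,6-dien-10-yn-1-yl]oxy}dimethylsilane, via 1,3-dilithiopropyne 6 (not isolated)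
Conditions: 5, nBuLi (2 equiv), TMEDA, Et2O–hexane, −78 °C; then 4, −78 °C → rt; H2O
Reagents that add atoms: none
Why: C-alkylation of the propargyl dianion: its sp3 carbanion is far more nucleophilic than the acetylide end, so SN2 attack on the primary allylic bromide should give the 1,5-enyne with a free terminal alkyne and no allylic transposition.

**Step 5**
Reactants: 7 terminal alkyne, 8 (2E)-3-iodoprop-2-en-1-ol
Product: 9 (2E,8E,12Z)-14-{[tert-butyl(dimethyl)silyl]oxy}-8,12-dimethyltetradeca-2,8,12-trien-4-yn-1-ol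
Conditions: PdCl2(PPh3)2 (cat.), CuI (cat.), Et3N, THF, rt
Reagents that add atoms: none
Why: Sonogashira coupling of a terminal alkyne with an alkenyl iodide keeps the E geometry of the iodide and tolerates the free hydroxyl and the silyl ether.

**Step 6**
Reactants: 9 enynol
Product: 10 [(2S,3S)-3-{(5E,9Z)-11-[(tert-butyldimethylsilyl)oxy]-5,9-dimethylundeca-5,9-dien-1-yn-1-yl}oxiran-2-yl]methanol
Conditions: Ti(OiPr)4 (cat.), L-(+)-diethyl tartrate (cat.), tBuOOH, 4 Å molecular sieves, CH2Cl2, −20 °C
Reagents that add atoms: tert-butyl hydroperoxide, CC(C)(C)OO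
Why: Sharpless asymmetric epoxidation should oxidise only the alkene of the free allylic alcohol, and with L-(+)-diethyl tartrate give the (2S,3S)-epoxide whose two carbons become C4 and C5 of the lactone; the other alkenes carry no free allylic hydroxyl and the alkyne is inert.

**Step 7**
Reactants: 10 epoxy alcohol
Product: 11 (2R,3S)-3-{(5E,9Z)-11-[(tert-butyldimethylsilyl)oxy]-5,9-dimethylundeca-5,9-dien-1-yn-1-yl}oxirane-2-carbaldehyde
Conditions: TEMPO (cat.), PhI(OAc)2, CH2Cl2, rt
Reagents that add atoms: none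
Why: Oxoammonium (TEMPO) oxidation of a primary alcohol to the aldehyde is mild enough to leave the epoxide, the alkyne and the trisubstituted alkenes alone; the change of descriptor at C2 is only a priority change.

**Step 8**
Reactants: 11 epoxy aldehyde, 12 triphenyl(propan-2-yl)phosphonium iodide
Product: 14 (2S,3S)-2-{(5E,9Z)-11-[(tert-butyldimethylsilyl)oxy]-5,9-dimethylundeca-5,9-dien-1-yn-1-yl}-3-(2-methylprop-1-en-1-yl)oxirane, via isopropylidene ylide 13 (not isolated)
Conditions: 12, nBuLi, THF, 0 °C; then 11, −78 → 0 °C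
Reagents that add atoms: none
Why: Wittig olefination with a non-stabilised ylide at low temperature builds the 2-methylprop-1-enyl group (no alkene geometry arises) and should not epimerise or open the trans-epoxide.

**Step 9**
Reactants: 14 trans-alkynyl vinyl epoxide
Product: 16 (4S,5S,10E,14Z)-16-{[tert-butyl(dimethyl)silyl]oxy}-2,10,14-trimethylhexadeca-2,10,14-trien-6-yne-4,5-diol, via trans carbonate 15 (not isolated)
Conditions: Pd(PPh3)4 (cat.), CO2 (1 atm), THF, 0 °C → rt; then K2CO3 (cat.), MeOH, rt
Reagents that add atoms: carbon dioxide, O=C=O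
Why: Zerovalent-palladium-catalysed insertion of CO2 into a vinyl epoxide (ionisation to a π-allylpalladium alkoxide, capture of CO2, closure anti to palladium) should give the trans carbonate with net retention at the allylic carbon, and methanolysis then frees the threo diol with the epoxide oxygen still on the future C4.

**Step 10**
Reactants: 16 threo diol
Product: 18 (4S,5R,6E,10E,14Z)-16-{[tert-butyl(dimethyl)silyl]oxy}-6-iodo-2,10,14-trimethylhexadeca-2,6,10,14-tetraene-4,5-diol, via alkenylstannane 17 (not isolated)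
Conditions: PdCl2(PPh3)2 (cat.), Bu3SnH, THF, 0 °C; then I2, CH2Cl2, −78 → 0 °C
Reagents that add atoms: iodine, II
Why: Palladium-catalysed syn hydrostannation of a propargylic alcohol should place tin on the alkyne carbon next to the carbinol with hydrogen cis to it, and iododestannylation with retention then gives the alkenyl iodide in which the chain is cis to the carbinol carbon, as in the target's exocyclic alkene; the descriptor at C5 changes only through the priority of iodine.

**Step 11**
Reactants: 18 iodo diol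
Product: 19 (4R,5S)-4-[(1E,5E,9Z)-11-{[tert-butyl(dimethyl)silyl]oxy}-1-iodo-5,9-dimethylundeca-1,5,9-trien-1-yl]-2-methoxy-5-(2-methylprop-1-en-1-yl)-1,3-dioxolane (both epimers at C2)
Conditions: HC(OMe)3, PPTS (cat.), CH2Cl2, rt
Reagents that add atoms: trimethyl orthoformate, COC(OC)OC
Why: Acid-catalysed transorthoesterification of a 1,2-diol gives the cyclic orthoformate, a temporary ring that hides both hydroxyls from the organolithium of the next step and later supplies the dioxolan-2-ylium leaving group.

**Step 12**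
Reactants: 19 iodoalkenyl orthoformate
Product: 24 (3E,4S,5R)-3-{(4E,8Z)-10-[(tert-butyldimethylsilyl)oxy]-4,8-dimethyldeca-4,8-dien-1-ylidene}-5-(2-methylprop-1-en-1-yl)-2-oxooxolan-4-yl formate, via alkenyllithium 20 (not isolated), via lithium carboxylate 21 (not isolated), via carboxylic acid 22 (not isolated), via dioxolanylium carboxylate 23 (not isolated)
Conditions: tBuLi (2.1 equiv), Et2O, −78 °C; CO2 (dry gas), −78 °C; then CH3SO3H (1.05 equiv), CH2Cl2, −78 → 0 °C
Reagents that add atoms: carbon dioxide, O=C=O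
Why: Proposed new method: iodine–lithium exchange gives alkenyllithium 20, whose only β-oxygen is a poor orthoester leaving group, so it should survive to be carboxylated at C3 (new C2–C3 bond); protonation of 21 gives acid 22, which protonates its own orthoformate, expels methanol and forms the 1,3-dioxolan-2-ylium carboxylate 23. The carboxylate oxygen then attacks C5 from the face opposite the departing ring oxygen (new O1–C5 bond) and so releases the C4 oxygen as a formate; the closest known reaction types are the carboxylate opening of dioxolan-2-ylium ions in the Prévost reaction and the carboxylation of alkenyllithiums, and what is new is their union in one flask with the acid acting as its own nucleophile. The lactone closes by a 5-exo-tet displacement in which the leaving dioxolanylium ring is fused across C4–C5, the counterpart of the anti opening of the trans-epoxide for which the orthoformate stands in. No new stereocenter is made: C5 is inverted stereospecifically, C4 keeps the oxygen of the Sharpless epoxide, and the exocyclic alkene keeps the geometry of the alkenyl iodide because alkenyllithiums are carboxylated with retention. The step needs attack at C5 and not at C4, and inversion and not ionisation: the first is secured by ring size (γ- against β-lactone) and the allylic activation of C5 by the 2-methylprop-1-enyl group, the second by the intramolecular, ion-paired nucleophile at low temperature in a weakly polar medium with a non-nucleophilic counter-ion.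

**Step 13**
Reactants: 24 lactone formate
Product: 25 (3E,4S,5R)-4-hydroxy-3-[(4E,8Z)-10-hydroxy-4,8-dimethyldeca-4,8-dien-1-ylidene]-5-(2-methylprop-1-en-1-yl)oxolan-2-one
Conditions: PPTS (cat.), MeOH, 40 °C
Reagents that add atoms: none
Why: Acid-catalysed methanolysis should cleave the formate (transesterification) and the primary silyl ether in one operation, while the lactone, its allylic C5–O bond and the alkenes survive these mild conditions.

**Step 14**
Reactants: 25 diol lactone, 26 (2E)-3-methylpent-2-enoic acid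
Product: 27 [(2Z,6E)-10-[(3E,4S,5R)-4-hydroxy-5-(2-methylprop-1-en-1-yl)-2-oxooxolan-3-ylidene]-3,7-dimethyldeca-2,6-dien-1-yl] (2E)-3-methylpent-2-enoate (target)
Conditions: DCC, DMAP (cat.), CH2Cl2, −20 → 0 °C
Reagents that add atoms: none
Why: Steglich esterification should acylate the primary allylic alcohol much faster than the hindered secondary C4 hydroxyl, and low temperature with catalytic DMAP limits deconjugation or E/Z isomerisation of the enoate.

**Compound list**
1 | nerol, (2Z)-3,7-dimethylocta-2,6-dien-1-ol | CC(C)=CCC/C(C)=C\CO | starting material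
2 | tert-butyl{[(2Z)-3,7-dimethylocta-2,6-dien-1-yl]oxy}dimethylsilane | CC(C)=CCC/C(C)=C\CO[Si](C)(C)C(C)(C)C | intermediate
3 | (2E,6Z)-8-{[tert-butyl(dimethyl)silyl]oxy}-2,6-dimethylocta-2,6-dien-1-ol | OC/C(C)=C/CC/C(C)=C\CO[Si](C)(C)C(C)(C)C | intermediate
4 | {[(2Z,6E)-8-bromo-3,7-dimethylocta-2,6-dien-1-yl]oxy}(tert-butyl)dimethylsilane | BrC/C(C)=C/CC/C(C)=C\CO[Si](C)(C)C(C)(C)C | intermediate
5 | 3-bromoprop-1-yne | C#CCBr | starting material
6 | 1,3-dilithiopropyne | [Li]CC#C[Li] | intermediate
7 | tert-butyl{[(2Z,6E)-3,7-dimethylundeca-2,6-dien-10-yn-1-yl]oxy}dimethylsilane | C#CCC/C(C)=C/CC/C(C)=C\CO[Si](C)(C)C(C)(C)C | intermediate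
8 | (2E)-3-iodoprop-2-en-1-ol | OC/C=C/I | starting material
9 | (2E,8E,12Z)-14-{[tert-butyl(dimethyl)silyl]oxy}-8,12-dimethyltetradeca-2,8,12-trien-4-yn-1-ol | OC/C=C/C#CCC/C(C)=C/CC/C(C)=C\CO[Si](C)(C)C(C)(C)C | intermediate
10 | [(2S,3S)-3-{(5E,9Z)-11-[(tert-butyldimethylsilyl)oxy]-5,9-dimethylundeca-5,9-dien-1-yn-1-yl}oxiran-2-yl]methanol | OC[C@@H]1O[C@H]1C#CCC/C(C)=C/CC/C(C)=C\CO[Si](C)(C)C(C)(C)C | intermediate
11 | (2R,3S)-3-{(5E,9Z)-11-[(tert-butyldimethylsilyl)oxy]-5,9-dimethylundeca-5,9-dien-1-yn-1-yl}oxirane-2-carbaldehyde | O=C[C@@H]1O[C@H]1C#CCC/C(C)=C/CC/C(C)=C\CO[Si](C)(C)C(C)(C)C | intermediate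
12 | triphenyl(propan-2-yl)phosphonium iodide | CC(C)[P+](c1ccccc1)(c1ccccc1)c1ccccc1.[I-] | starting material
13 | triphenyl(propan-2-ylidene)phosphorane | CC(C)=P(c1ccccc1)(c1ccccc1)c1ccccc1 | intermediate
14 | (2S,3S)-2-{(5E,9Z)-11-[(tert-butyldimethylsilyl)oxy]-5,9-dimethylundeca-5,9-dien-1-yn-1-yl}-3-(2-methylprop-1-en-1-yl)oxirane | CC(C)=C[C@@H]1O[C@H]1C#CCC/C(C)=C/CC/C(C)=C\CO[Si](C)(C)C(C)(C)C | intermediate
15 | (4S,5S)-4-{(5E,9Z)-11-[(tert-butyldimethylsilyl)oxy]-5,9-dimethylundeca-5,9-dien-1-yn-1-yl}-5-(2-methylprop-1-en-1-yl)-1,3-dioxolan-2-one | CC(C)=C[C@@H]1OC(=O)O[C@H]1C#CCC/C(C)=C/CC/C(C)=C\CO[Si](C)(C)C(C)(C)C | intermediate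
16 | (4S,5S,10E,14Z)-16-{[tert-butyl(dimethyl)silyl]oxy}-2,10,14-trimethylhexadeca-2,10,14-trien-6-yne-4,5-diol | CC(C)=C[C@H](O)[C@@H](O)C#CCC/C(C)=C/CC/C(C)=C\CO[Si](C)(C)C(C)(C)C | intermediate
17 | (4S,5R,6E,10E,14Z)-16-{[tert-butyl(dimethyl)silyl]oxy}-2,10,14-trimethyl-6-(tributylstannyl)hexadeca-2,6,10,14-tetraene-4,5-diol | CC(C)=C[C@H](O)[C@@H](O)/C(=C\CC/C(C)=C/CC/C(C)=C\CO[Si](C)(C)C(C)(C)C)[Sn](CCCC)(CCCC)CCCC | intermediate
18 | (4S,5R,6E,10E,14Z)-16-{[tert-butyl(dimethyl)silyl]oxy}-6-iodo-2,10,14-trimethylhexadeca-2,6,10,14-tetraene-4,5-diol | CC(C)=C[C@H](O)[C@@H](O)/C(I)=C\CC/C(C)=C/CC/C(C)=C\CO[Si](C)(C)C(C)(C)C | intermediate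
19 | (4R,5S)-4-[(1E,5E,9Z)-11-{[tert-butyl(dimethyl)silyl]oxy}-1-iodo-5,9-dimethylundeca-1,5,9-trien-1-yl]-2-methoxy-5-(2-methylprop-1-en-1-yl)-1,3-dioxolane, both epimers at C2 | CC(C)=C[C@@H]1OC(OC)O[C@H]1/C(I)=C\CC/C(C)=C/CC/C(C)=C\CO[Si](C)(C)C(C)(C)C | intermediate
20 | alkenyllithium from 19 (lithium in place of iodine, same configuration) | CC(C)=C[C@@H]1OC(OC)O[C@H]1/C([Li])=C\CC/C(C)=C/CC/C(C)=C\CO[Si](C)(C)C(C)(C)C | intermediate
21 | lithium carboxylate from 20 (CO2Li in place of lithium, same configuration) | CC(C)=C[C@@H]1OC(OC)O[C@H]1/C(C(=O)[O-])=C\CC/C(C)=C/CC/C(C)=C\CO[Si](C)(C)C(C)(C)C.[Li+] | intermediate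
22 | (2E)-alk-2-enoic acid from 21 (CO2H on the former iodo carbon, orthoformate intact) | CC(C)=C[C@@H]1OC(OC)O[C@H]1/C(C(=O)O)=C\CC/C(C)=C/CC/C(C)=C\CO[Si](C)(C)C(C)(C)C | intermediate
23 | 1,3-dioxolan-2-ylium carboxylate zwitterion from 22 (loss of methanol) | CC(C)=C[C@@H]1O[CH+]O[C@H]1/C(C(=O)[O-])=C\CC/C(C)=C/CC/C(C)=C\CO[Si](C)(C)C(C)(C)C | intermediate
24 | (3E,4S,5R)-3-{(4E,8Z)-10-[(tert-butyldimethylsilyl)oxy]-4,8-dimethyldeca-4,8-dien-1-ylidene}-5-(2-methylprop-1-en-1-yl)-2-oxooxolan-4-yl formate | CC(C)(C)[Si](C)(C)OC/C=C(/C)CC/C=C(\C)CC/C=C1/C(=O)O[C@H](C=C(C)C)[C@H]1OC=O | intermediate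
25 | (3E,4S,5R)-4-hydroxy-3-[(4E,8Z)-10-hydroxy-4,8-dimethyldeca-4,8-dien-1-ylidene]-5-(2-methylprop-1-en-1-yl)oxolan-2-one | OC/C=C(/C)CC/C=C(\C)CC/C=C1/C(=O)O[C@H](C=C(C)C)[C@H]1O | intermediate
26 | (2E)-3-methylpent-2-enoic acid | CC/C(C)=C/C(=O)O | starting material
27 | [(2Z,6E)-10-[(3E,4S,5R)-4-hydroxy-5-(2-methylprop-1-en-1-yl)-2-oxooxolan-3-ylidene]-3,7-dimethyldeca-2,6-dien-1-yl] (2E)-3-methylpent-2-enoate | CC/C(C)=C/C(=O)OC/C=C(/C)CC/C=C(\C)CC/C=C1/C(=O)O[C@H](C=C(C)C)[C@H]1O | target

**Totals**
Total step count: 14. Longest linear sequence: 14 steps (nerol to 27).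

**Steps most likely to fail**

Step 12 (proposed new method). The dioxolanylium ion may ionise at the allylic C5 to an open allyl cation before the carboxylate attacks. That would erode the inversion at C5 and allow capture at the dimethyl-substituted terminus or loss of a proton to a diene. The alkenyllithium may also undergo β-alkoxide elimination to an allene. The fallback uses known chemistry and closes the lactone by ordinary acylation instead of displacement. It sets out from epoxide 14, which is hydrated (H2O, cat. HClO4, THF, 0 °C) with inversion at the allylic carbon to the erythro diol (4R,5S,10E,14Z)-16-{[tert-butyl(dimethyl)silyl]oxy}-2,10,14-trimethylhexadeca-2,10,14-trien-6-yne-4,5-diol F1, which already has the configuration of the target at both carbinol carbons. Hydrostannation and iodination as in step 10 should give the iodo diol (4R,5R,6E,10E,14Z)-16-{[tert-butyl(dimethyl)silyl]oxy}-6-iodo-2,10,14-trimethylhexadeca-2,6,10,14-tetraene-4,5-diol F2. Treatment with tBuLi (4 equiv) and CO2, then aqueous citric acid, lets the γ-hydroxy acid lactonise with retention to (3E,4S,5R)-3-{(4E,8Z)-10-[(tert-butyldimethylsilyl)oxy]-4,8-dimethyldeca-4,8-dien-1-ylidene}-4-hydroxy-5-(2-methylprop-1-en-1-yl)oxolan-2-one F3. Desilylation under the conditions of step 13 comes back to the route at 25.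

Step 9. Zerovalent palladium may add oxidatively at the propargylic C–O bond (allenylpalladium pathway) instead of the allylic one, and the π-allyl intermediate may epimerise at the allylic carbon by π–σ–π interconversion. The fallback leaves the π-allyl manifold for nucleophilic halide catalysis. With nBu4NBr (cat.) under CO2 pressure (10 bar, 60 °C), bromide opens the epoxide, the alkoxide takes up CO2 and the alkyl carbonate displaces bromide. Retention then arises from two SN2 inversions and no organopalladium species can form. It sets out from 14 and comes back at carbonate 15, which is methanolysed to 16 as before.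

Step 10. The hydrometalation may be poorly regioselective, with tin delivered to the distal alkyne carbon, and the alkenylstannane may be protodestannylated before iodination. The fallback removes tin, iodide and organolithium. It sets out from 16, which is converted (HC(OMe)3, PPTS cat.) to the alkyne orthoformate (4S,5S)-4-{(5E,9Z)-11-[(tert-butyldimethylsilyl)oxy]-5,9-dimethylundeca-5,9-dien-1-yn-1-yl}-2-methoxy-5-(2-methylprop-1-en-1-yl)-1,3-dioxolane F4. Copper hydride-catalysed hydrocarboxylation ((IMes)CuF cat., IMes = 1,3-dimesitylimidazol-2-ylidene, HSi(OEt)3, CO2 1 atm, dioxane, 70 °C, aqueous work-up) adds Cu–H syn, with copper at the alkyne carbon next to the oxygenated carbon, and inserts CO2. This comes back to the route at acid 22, which is closed to 24 with catalytic CH3SO3H in CH2Cl2.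

**Further compounds**
F1 | step 12 | (4R,5S,10E,14Z)-16-{[tert-butyl(dimethyl)silyl]oxy}-2,10,14-trimethylhexadeca-2,10,14-trien-6-yne-4,5-diol | CC(C)=C[C@@H](O)[C@@H](O)C#CCC/C(C)=C/CC/C(C)=C\CO[Si](C)(C)C(C)(C)C
F2 | step 12 | (4R,5R,6E,10E,14Z)-16-{[tert-butyl(dimethyl)silyl]oxy}-6-iodo-2,10,14-trimethylhexadeca-2,6,10,14-tetraene-4,5-diol | CC(C)=C[C@@H](O)[C@@H](O)/C(I)=C\CC/C(C)=C/CC/C(C)=C\CO[Si](C)(C)C(C)(C)C
F3 | step 12 | (3E,4S,5R)-3-{(4E,8Z)-10-[(tert-butyldimethylsilyl)oxy]-4,8-dimethyldeca-4,8-dien-1-ylidene}-4-hydroxy-5-(2-methylprop-1-en-1-yl)oxolan-2-one | CC(C)(C)[Si](C)(C)OC/C=C(/C)CC/C=C(\C)CC/C=C1/C(=O)O[C@H](C=C(C)C)[C@H]1O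
F0 | step 9 | none | none
F4 | step 10 | (4S,5S)-4-{(5E,9Z)-11-[(tert-butyldimethylsilyl)oxy]-5,9-dimethylundeca-5,9-dien-1-yn-1-yl}-2-methoxy-5-(2-methylprop-1-en-1-yl)-1,3-dioxolane | CC(C)=C[C@@H]1OC(OC)O[C@H]1C#CCC/C(C)=C/CC/C(C)=C\CO[Si](C)(C)C(C)(C)C
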